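**Retrosynthetic overview**

- The target is a linear pentamer A–O–B–O–C–O–D–O–E; all thirteen hydroxyls travel as methyl ethers (one as the last Dakin phenol) and are freed together by BBr3 at the end.
- The plan rests on ring D: C1 carries the ether oxygen to ring C, C3 and C4 carry hydroxyl, C5 carries the ether oxygen to ring E, and C2 and C6 carry hydrogen. A 2,3-dialkoxycyclobutenone (C1–C4 with the C3/C4 oxygens) and an aryloxyacetylene (C5, C6 with the ring E ether) deliver this pattern in one benzannulation.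
- Ring D is the only ring built: 2,3-dimethoxycyclobut-2-en-1-one (from dimethyl squarate) plus 3,4,5-trimethoxyphenoxyacetylene (ring E, from 3,4,5-trimethoxyphenol and trichloroethylene).
- Rings C, B and A are bought as bromobenzaldehydes and attached in that order at the growing phenol by copper-catalysed O-arylation followed by Dakin oxidation; each Dakin step turns the formyl carbon into the oxygen needed next (ring C: formyl ortho to the new ether; rings B and A: formyl para).
- Ring order: E (bought), D (formed, step 6), then C, B, A (attached, steps 7–12), global demethylation last.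

Key step: step 6

Remark on the chemistry: the target has no stereocentre; the three chiral intermediates of the route are racemic and lose their stereocentre in later steps.

**Route**

Step 1
Reactants: 1 dimethyl squarate (3,4-dimethoxycyclobut-3-ene-1,2-dione)
Product: 2 4-hydroxy-2,3-dimethoxycyclobut-2-en-1-one (racemic)
Conditions: LiAlH(OtBu)3 (1.1 equiv), THF, −78 °C; then Na2SO4·10H2O, −78 → 0 °C, filtration
Reagents that add atoms: none
Why: Chemoselective 1,2-hydride reduction of one squarate carbonyl by the bulky alkoxyaluminium hydride at low temperature should stop at the 4-hydroxycyclobutenone, whose carbinol carbon forms racemic and becomes CH2 in step 3, and the neutral non-aqueous quench avoids the acid-induced loss of methanol to the cyclobutenedione.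

Step 2
Reactants: 2 4-hydroxy-2,3-dimethoxycyclobut-2-en-1-one
Product: 3 O-(2,3-dimethoxy-4-oxocyclobut-2-en-1-yl) O-phenyl carbonothioate (racemic)
Conditions: PhOC(S)Cl (1.2 equiv), pyridine, DMAP (cat.), CH2Cl2, 0 °C
Reagents that add atoms: O-phenyl chlorothionoformate, S=C(Cl)Oc1ccccc1
Why: O-Acylation of the secondary alcohol to the aryl thionocarbonate (first half of a Barton–McCombie deoxygenation) runs under basic, acid-free conditions, so the ionisation-prone 4-position should stay intact.

Step 3
Reactants: 3 O-(2,3-dimethoxy-4-oxocyclobut-2-en-1-yl) O-phenyl carbonothioate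
Product: 4 2,3-dimethoxycyclobut-2-en-1-one
Conditions: (Me3Si)3SiH (1.3 equiv), Et3B (cat.), trace air, PhMe, 0 °C → rt
Reagents that add atoms: none
Why: In this Barton–McCombie radical deoxygenation the silyl radical adds to C=S, β-scission gives the delocalised oxocyclobutenyl radical, and the bulky hydridic silane is expected to transfer hydrogen to the unsubstituted, more electrophilic CH terminus, which keeps the fully substituted dimethoxy enone, while Et3B/air initiation keeps the temperature below that of cyclobutenone ring opening.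

Step 4
Reactants: 5 3,4,5-trimethoxyphenol; 6 trichloroethylene
Product: 7 5-{[(E)-1,2-dichloroethenyl]oxy}-1,2,3-trimethoxybenzene
Conditions: K2CO3, DMF, 70 °C
Reagents that add atoms: none
Why: Base converts trichloroethylene into dichloroacetylene and the phenoxide adds to it in anti fashion (base-mediated vinylation of a phenol), which should give the (E)-1,2-dichlorovinyl ether.

Step 5
Reactants: 7 5-{[(E)-1,2-dichloroethenyl]oxy}-1,2,3-trimethoxybenzene
Product: 10 5-(ethynyloxy)-1,2,3-trimethoxybenzene, via chloroalkyne 8 (not isolated), via lithium acetylide 9 (not isolated)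
Conditions: n-BuLi (2.3 equiv), THF, −78 → −40 °C; MeOH, −78 °C; cold filtration through basic alumina, used at once
Reagents that add atoms: none
Why: Dehydrochlorination by the first equivalent of n-BuLi and chlorine–lithium exchange by the second (the standard dichlorovinyl ether route to ynol ethers) should give the lithium acetylide, which methanol protonates to the terminal aryl ynol ether, kept cold and in solution because such alkynes polymerise on storage.

Step 6
Reactants: 4 2,3-dimethoxycyclobut-2-en-1-one; 10 5-(ethynyloxy)-1,2,3-trimethoxybenzene (1.5 equiv)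
Product: 15 3,4-dimethoxy-5-(3,4,5-trimethoxyphenoxy)phenol, via vinylketene 11 (not isolated), via vinylcyclobutenone 12 (not isolated), via dienylketene 13 (not isolated), via cyclohexadienone 14 (not isolated)
Conditions: PhMe (0.2 M), sealed tube, argon, 110 → 140 °C
Reagents that add atoms: none
Why: Heating opens 4 by four-electron electrocyclic ring opening to vinylketene 11, whose electrophilic carbonyl carbon is attacked by the nucleophilic CH terminus of ynol ether 10 in a regioselective (2+2) cycloaddition that forms C1–C6 and C4–C5 and closes the transient four-membered ring of 12. The methoxy group on the sp3 carbon of 12 rotates outward in the second four-electron opening, so the vinyl group turns inward and the (Z)-dienylketene 13 is set up for cyclisation. Ring D is then closed by thermal disrotatory six-electron electrocyclisation (C1–C2), and dienone 14 tautomerises to the phenol, free at C1. The closest known reaction type is the Danheiser benzannulation of cyclobutenones with alkoxy- and siloxyalkynes. No stereocentre remains, since the quaternary centre of racemic 12 becomes aromatic C4. The step needs regiocontrol, which the polarised ynol ether secures by placing the aryloxy group meta to the new hydroxyl and next to the methoxy carbons, and the aryl ynol ether has no β-hydrogen on its oxygen substituent, so it cannot fragment to a ketene by retro-ene reaction at this temperature.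

Step 7
Reactants: 15 3,4-dimethoxy-5-(3,4,5-trimethoxyphenoxy)phenol; 16 2-bromo-3,4,5-trimethoxybenzaldehyde
Product: 17 2-[3,4-dimethoxy-5-(3,4,5-trimethoxyphenoxy)phenoxy]-3,4,5-trimethoxybenzaldehyde
Conditions: CuI (10 mol %), picolinic acid (20 mol %), K3PO4, DMSO, 90 °C, argon
Reagents that add atoms: none
Why: In this Ullmann-type O-arylation under monovalent copper catalysis the unhindered, electron-rich phenol should couple with the aryl bromide, whose ortho-formyl group assists C–Br activation and is non-enolisable and inert to K3PO4.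

Step 8
Reactants: 17 2-[3,4-dimethoxy-5-(3,4,5-trimethoxyphenoxy)phenoxy]-3,4,5-trimethoxybenzaldehyde
Product: 19 2-[3,4-dimethoxy-5-(3,4,5-trimethoxyphenoxy)phenoxy]-3,4,5-trimethoxyphenol, via aryl formate 18 (not isolated)
Conditions: mCPBA (1.3 equiv), CH2Cl2, 0 °C → rt; aq. Na2S2O3/NaHCO3 wash; then K2CO3 (cat.), MeOH, rt
Reagents that add atoms: mCPBA (3-chloroperoxybenzoic acid), OOC(=O)c1cccc(Cl)c1
Why: In this Dakin oxidation in its Baeyer–Villiger form the electron-rich aryl group (ortho-aryloxy, para-methoxy) should migrate in the Criegee adduct to give the formate, and mild methanolysis frees the phenol at C1 of ring C, the oxygen that will carry ring B.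

Step 9
Reactants: 19 2-[3,4-dimethoxy-5-(3,4,5-trimethoxyphenoxy)phenoxy]-3,4,5-trimethoxyphenol; 20 4-bromo-3,5-dimethoxybenzaldehyde
Product: 21 4-{2-[3,4-dimethoxy-5-(3,4,5-trimethoxyphenoxy)phenoxy]-3,4,5-trimethoxyphenoxy}-3,5-dimethoxybenzaldehyde
Conditions: CuI (10 mol %), picolinic acid (20 mol %), K3PO4, DMSO, 105 °C, argon
Reagents that add atoms: none
Why: In this Ullmann-type O-arylation the para-formyl group activates the C–Br bond flanked by two methoxy groups, and the picolinic acid ligand system is chosen because it tolerates ortho substituents on both coupling partners.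

Step 10
Reactants: 21 4-{2-[3,4-dimethoxy-5-(3,4,5-trimethoxyphenoxy)phenoxy]-3,4,5-trimethoxyphenoxy}-3,5-dimethoxybenzaldehyde
Product: 23 4-{2-[3,4-dimethoxy-5-(3,4,5-trimethoxyphenoxy)phenoxy]-3,4,5-trimethoxyphenoxy}-3,5-dimethoxyphenol, via aryl formate 22 (not isolated)
Conditions: mCPBA (1.3 equiv), CH2Cl2, 0 °C → rt; aq. Na2S2O3/NaHCO3 wash; then K2CO3 (cat.), MeOH, rt
Reagents that add atoms: mCPBA (3-chloroperoxybenzoic acid), OOC(=O)c1cccc(Cl)c1
Why: In this Dakin oxidation (Baeyer–Villiger aryl migration, then formate methanolysis) the para-aryloxy group drives aryl migration as in the conversion of 3,4,5-trialkoxybenzaldehydes into phenols, and the new hydroxyl sits at C1 of ring B, where ring A is attached.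

Step 11
Reactants: 23 4-{2-[3,4-dimethoxy-5-(3,4,5-trimethoxyphenoxy)phenoxy]-3,4,5-trimethoxyphenoxy}-3,5-dimethoxyphenol; 20 4-bromo-3,5-dimethoxybenzaldehyde
Product: 24 4-(4-{2-[3,4-dimethoxy-5-(3,4,5-trimethoxyphenoxy)phenoxy]-3,4,5-trimethoxyphenoxy}-3,5-dimethoxyphenoxy)-3,5-dimethoxybenzaldehyde
Conditions: CuI (10 mol %), picolinic acid (20 mol %), K3PO4, DMSO, 100 °C, argon
Reagents that add atoms: none
Why: This Ullmann-type O-arylation pairs a phenol with two free ortho positions with the same para-formyl-activated bromide as in step 9, so it should be the easier of the two couplings with this bromide.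

Step 12
Reactants: 24 4-(4-{2-[3,4-dimethoxy-5-(3,4,5-trimethoxyphenoxy)phenoxy]-3,4,5-trimethoxyphenoxy}-3,5-dimethoxyphenoxy)-3,5-dimethoxybenzaldehyde
Product: 26 4-(4-{2-[3,4-dimethoxy-5-(3,4,5-trimethoxyphenoxy)phenoxy]-3,4,5-trimethoxyphenoxy}-3,5-dimethoxyphenoxy)-3,5-dimethoxyphenol, via aryl formate 25 (not isolated)
Conditions: mCPBA (1.3 equiv), CH2Cl2, 0 °C → rt; aq. Na2S2O3/NaHCO3 wash; then K2CO3 (cat.), MeOH, rt
Reagents that add atoms: mCPBA (3-chloroperoxybenzoic acid), OOC(=O)c1cccc(Cl)c1
Why: This third Dakin oxidation (Baeyer–Villiger aryl migration, then methanolysis) should install the para oxygen of ring A directly as a free hydroxyl.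

Step 13
Reactants: 26 4-(4-{2-[3,4-dimethoxy-5-(3,4,5-trimethoxyphenoxy)phenoxy]-3,4,5-trimethoxyphenoxy}-3,5-dimethoxyphenoxy)-3,5-dimethoxyphenol
Product: 27 2-(4-{2-[3,4-dihydroxy-5-(3,4,5-trihydroxyphenoxy)phenoxy]-3,4,5-trihydroxyphenoxy}-3,5-dihydroxyphenoxy)benzene-1,3,5-triol (target, CNP0154768.0)
Conditions: BBr3 (large excess), CH2Cl2, −78 °C → rt, argon; then H2O, 0 °C; Sephadex LH-20 or reversed-phase purification under argon
Reagents that add atoms: none
Why: In this Lewis-acid cleavage of aryl methyl ethers BBr3 coordinates each methoxy oxygen and bromide removes the methyl group by SN2, whereas the four diaryl ether bonds offer no sp3 carbon for attack and should persist, so hydrolysis should free all thirteen phenols.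

**Compound list**

1 | dimethyl squarate (3,4-dimethoxycyclobut-3-ene-1,2-dione) | COC1=C(OC)C(=O)C1=O | starting material
2 | 4-hydroxy-2,3-dimethoxycyclobut-2-en-1-one (racemic) | O=C1C(O)C(OC)=C1OC | intermediate
3 | O-(2,3-dimethoxy-4-oxocyclobut-2-en-1-yl) O-phenyl carbonothioate (racemic) | O=C1C(OC(=S)Oc2ccccc2)C(OC)=C1OC | intermediate
4 | 2,3-dimethoxycyclobut-2-en-1-one | COC1=C(OC)C(=O)C1 | intermediate
5 | 3,4,5-trimethoxyphenol | COc1cc(O)cc(OC)c1OC | starting material
6 | trichloroethylene | ClC=C(Cl)Cl | starting material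
7 | 5-{[(E)-1,2-dichloroethenyl]oxy}-1,2,3-trimethoxybenzene | Cl/C=C(/Cl)Oc1cc(OC)c(OC)c(OC)c1 | intermediate
8 | 5-[(chloroethynyl)oxy]-1,2,3-trimethoxybenzene (chloroalkyne) | ClC#COc1cc(OC)c(OC)c(OC)c1 | intermediate
9 | lithium (3,4,5-trimethoxyphenoxy)acetylide | [Li]C#COc1cc(OC)c(OC)c(OC)c1 | intermediate
10 | 5-(ethynyloxy)-1,2,3-trimethoxybenzene | C#COc1cc(OC)c(OC)c(OC)c1 | intermediate
11 | 2,3-dimethoxybuta-1,3-dien-1-one (vinylketene) | O=C=C(OC)C(OC)=C | intermediate
12 | 4-methoxy-4-(1-methoxyethenyl)-3-(3,4,5-trimethoxyphenoxy)cyclobut-2-en-1-one (racemic) | O=C1C=C(Oc2cc(OC)c(OC)c(OC)c2)C1(OC)C(OC)=C | intermediate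
13 | (3Z)-4,5-dimethoxy-3-(3,4,5-trimethoxyphenoxy)hexa-1,3,5-trien-1-one (dienylketene) | O=C=C/C(Oc1cc(OC)c(OC)c(OC)c1)=C(/OC)C(OC)=C | intermediate
14 | 4,5-dimethoxy-3-(3,4,5-trimethoxyphenoxy)cyclohexa-2,4-dien-1-one | O=C1C=C(Oc2cc(OC)c(OC)c(OC)c2)C(OC)=C(OC)C1 | intermediate
15 | 3,4-dimethoxy-5-(3,4,5-trimethoxyphenoxy)phenol | COc1cc(O)cc(Oc2cc(OC)c(OC)c(OC)c2)c1OC | intermediate
16 | 2-bromo-3,4,5-trimethoxybenzaldehyde | O=Cc1cc(OC)c(OC)c(OC)c1Br | starting material
17 | 2-[3,4-dimethoxy-5-(3,4,5-trimethoxyphenoxy)phenoxy]-3,4,5-trimethoxybenzaldehyde | O=Cc1cc(OC)c(OC)c(OC)c1Oc1cc(OC)c(OC)c(Oc2cc(OC)c(OC)c(OC)c2)c1 | intermediate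
18 | 2-[3,4-dimethoxy-5-(3,4,5-trimethoxyphenoxy)phenoxy]-3,4,5-trimethoxyphenyl formate | O=COc1cc(OC)c(OC)c(OC)c1Oc1cc(OC)c(OC)c(Oc2cc(OC)c(OC)c(OC)c2)c1 | intermediate
19 | 2-[3,4-dimethoxy-5-(3,4,5-trimethoxyphenoxy)phenoxy]-3,4,5-trimethoxyphenol | Oc1cc(OC)c(OC)c(OC)c1Oc1cc(OC)c(OC)c(Oc2cc(OC)c(OC)c(OC)c2)c1 | intermediate
20 | 4-bromo-3,5-dimethoxybenzaldehyde | O=Cc1cc(OC)c(Br)c(OC)c1 | starting material
21 | 4-{2-[3,4-dimethoxy-5-(3,4,5-trimethoxyphenoxy)phenoxy]-3,4,5-trimethoxyphenoxy}-3,5-dimethoxybenzaldehyde | O=Cc1cc(OC)c(Oc2cc(OC)c(OC)c(OC)c2Oc2cc(OC)c(OC)c(Oc3cc(OC)c(OC)c(OC)c3)c2)c(OC)c1 | intermediate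
22 | 4-{2-[3,4-dimethoxy-5-(3,4,5-trimethoxyphenoxy)phenoxy]-3,4,5-trimethoxyphenoxy}-3,5-dimethoxyphenyl formate | O=COc1cc(OC)c(Oc2cc(OC)c(OC)c(OC)c2Oc2cc(OC)c(OC)c(Oc3cc(OC)c(OC)c(OC)c3)c2)c(OC)c1 | intermediate
23 | 4-{2-[3,4-dimethoxy-5-(3,4,5-trimethoxyphenoxy)phenoxy]-3,4,5-trimethoxyphenoxy}-3,5-dimethoxyphenol | Oc1cc(OC)c(Oc2cc(OC)c(OC)c(OC)c2Oc2cc(OC)c(OC)c(Oc3cc(OC)c(OC)c(OC)c3)c2)c(OC)c1 | intermediate
24 | 4-(4-{2-[3,4-dimethoxy-5-(3,4,5-trimethoxyphenoxy)phenoxy]-3,4,5-trimethoxyphenoxy}-3,5-dimethoxyphenoxy)-3,5-dimethoxybenzaldehyde | O=Cc1cc(OC)c(Oc2cc(OC)c(Oc3cc(OC)c(OC)c(OC)c3Oc3cc(OC)c(OC)c(Oc4cc(OC)c(OC)c(OC)c4)c3)c(OC)c2)c(OC)c1 | intermediate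
25 | 4-(4-{2-[3,4-dimethoxy-5-(3,4,5-trimethoxyphenoxy)phenoxy]-3,4,5-trimethoxyphenoxy}-3,5-dimethoxyphenoxy)-3,5-dimethoxyphenyl formate | O=COc1cc(OC)c(Oc2cc(OC)c(Oc3cc(OC)c(OC)c(OC)c3Oc3cc(OC)c(OC)c(Oc4cc(OC)c(OC)c(OC)c4)c3)c(OC)c2)c(OC)c1 | intermediate
26 | 4-(4-{2-[3,4-dimethoxy-5-(3,4,5-trimethoxyphenoxy)phenoxy]-3,4,5-trimethoxyphenoxy}-3,5-dimethoxyphenoxy)-3,5-dimethoxyphenol | Oc1cc(OC)c(Oc2cc(OC)c(Oc3cc(OC)c(OC)c(OC)c3Oc3cc(OC)c(OC)c(Oc4cc(OC)c(OC)c(OC)c4)c3)c(OC)c2)c(OC)c1 | intermediate
27 | 2-(4-{2-[3,4-dihydroxy-5-(3,4,5-trihydroxyphenoxy)phenoxy]-3,4,5-trihydroxyphenoxy}-3,5-dihydroxyphenoxy)benzene-1,3,5-triol | Oc1cc(O)c(Oc2cc(O)c(Oc3cc(O)c(O)c(O)c3Oc3cc(O)c(O)c(Oc4cc(O)c(O)c(O)c4)c3)c(O)c2)c(O)c1 | target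

**Step count and risks**

Total step count: 13. Longest linear sequence: 11 steps (steps 1–3, then 6–13, from dimethyl squarate).

The three steps most likely to fail:

1. Step 3 (radical deoxygenation to cyclobutenone 4). The hydrogen atom may be transferred to the methoxy-bearing end of the delocalised oxocyclobutenyl radical, which would give the transposed 3,4-dimethoxy enone, or the allylic thionocarbonate may undergo a [3,3] shift or ionise before the chain starts. The fallback replaces the radical chain by a two-electron reductive cleavage of an α-acyloxy ketone. It sets out from 2: acetylation (Ac2O, pyridine, 0 °C) should give 2,3-dimethoxy-4-oxocyclobut-2-en-1-yl acetate F1. Treatment with SmI2 (2.2 equiv) in THF/MeOH at −78 °C (electron transfer to the carbonyl, loss of acetate, protonation on carbon by methanol at the unsubstituted position) should then come back to the route at 4.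

2. Step 6 (benzannulation). The terminal aryloxyalkyne may polymerise at the temperature needed to open the cyclobutenone, and the product phenol may be acylated by the vinylketene. The fallback gives up the de novo construction of ring D and makes the same phenol by conventional arene chemistry. It sets out from 5: Ullmann-type coupling (CuI, picolinic acid, K3PO4, DMSO, 90 °C) with commercial 3-bromo-4,5-dimethoxybenzaldehyde (O=Cc1cc(Br)c(OC)c(OC)c1) should give 3,4-dimethoxy-5-(3,4,5-trimethoxyphenoxy)benzaldehyde F2. Baeyer–Villiger oxidation with mCPBA should give 3,4-dimethoxy-5-(3,4,5-trimethoxyphenoxy)phenyl formate F3, and methanolysis (K2CO3, MeOH) comes back to the route at 15.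

3. Step 13 (twelvefold demethylation). Ether cleavage may stop short of completion, and the pyrogallol rings of the free tridecaphenol may be oxidised by air during aqueous work-up and chromatography. The fallback does not isolate the free phenol from the BBr3 reaction. It sets out from 26: after BBr3 treatment and evaporation, the crude product is acetylated (Ac2O, pyridine, DMAP) to the tridecaacetate of the target F4, which is stable and can be purified on silica away from partly methylated material. Deacetylation with NH4OAc in degassed aqueous MeOH at rt then comes back to the route at 27.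

**Further compounds**

F1 | step 3 | 2,3-dimethoxy-4-oxocyclobut-2-en-1-yl acetate (racemic) | CC(=O)OC1C(=O)C(OC)=C1OC
F2 | step 6 | 3,4-dimethoxy-5-(3,4,5-trimethoxyphenoxy)benzaldehyde | O=Cc1cc(OC)c(OC)c(Oc2cc(OC)c(OC)c(OC)c2)c1
F3 | step 6 | 3,4-dimethoxy-5-(3,4,5-trimethoxyphenoxy)phenyl formate | O=COc1cc(OC)c(OC)c(Oc2cc(OC)c(OC)c(OC)c2)c1
F4 | step 13 | tridecaacetate of the target | CC(=O)Oc1cc(OC(C)=O)c(Oc2cc(OC(C)=O)c(Oc3cc(OC(C)=O)c(OC(C)=O)c(OC(C)=O)c3Oc3cc(OC(C)=O)c(OC(C)=O)c(Oc4cc(OC(C)=O)c(OC(C)=O)c(OC(C)=O)c4)c3)c(OC(C)=O)c2)c(OC(C)=O)c1
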